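**Plan**

- Locants: O1, C2, C3, C4, C8a and rings A, B, C belong to the first flavanone unit; the double-primed ones (O1'', C2'', C3'', C4'', C8a'', rings A'', B'', C'') belong to the second.
- Cuts: after O-debenzylation, each pyranone ring is cut at its aryl ether bond and its acyl–carbon bond (O1''–C8a'' and C3''–C4''; likewise O1–C8a and C3–C4). This leaves a meso 1,4-diaryl-but-2-yne-1,4-diol (chain C2–C3≡C3''–C2'') and two 4-(benzyloxy)-2-fluorobenzaldehydes. The diol is cut at C2–C3 and C2''–C3'' to acetylene and two 4-(benzyloxy)benzaldehydes.
- Enabling feature: the 1,4-diketone C4(=O)–C3–C3''–C4''(=O), in which each carbonyl carbon sits ortho to the ether oxygen (O1 on ring A, O1'' on ring A''). A 2-fluorobenzaldehyde can therefore act as SNAr electrophile at C8a/C8a'' and, through its Breslow intermediate, as acyl anion at C4/C4''.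
- Forward order: the chain first (diol); then, in one flask, both aryl ethers, ring C by alkyne hydroacylation (which leaves the enone C4=O/C3=C3''), and ring C'' by Stetter addition to C3''; debenzylation last. The alkyne is the oxidation-level helper for the C3–C3'' single bond and is used up by the two formyl C–H additions.
- Stereochemistry: the heterochiral C2/C2'' relation is that of the meso diol, which is separated from its racemic diastereomer and not touched again. C3 and C3'' are set in the key step and, being α to ketones, should settle to 2,3-trans in each ring, which is the meso target.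

Key step: step 2

Remark: the target is the meso isomer (2S,3R,2''R,3''S) with both pyranone rings 2,3-trans, so only relative configuration has to be controlled; chiral intermediates are racemic. Step 1 has no intrinsic diastereocontrol, and the meso diol is taken on after separation.

**Route**

Step 1
Reactants: 1 4-(benzyloxy)benzaldehyde (2 equiv); 2 acetylene
Product: 3 meso-(1R,4S)-1,4-bis[4-(benzyloxy)phenyl]but-2-yne-1,4-diol
Conditions: EtMgBr (2 equiv), acetylene, Et2O–THF, 0 °C to reflux; then 1, 0 °C to rt; aqueous work-up; fractional crystallisation of the meso diol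
Reagents that add atoms: none
Why: Double Grignard 1,2-addition of the acetylene bis-Grignard reagent to the aldehyde should build the C2–C3≡C3''–C2'' chain in one operation; the two carbinol centres form without mutual control, so the meso diol, which carries the heterochiral C2/C2'' relation of the target, is to be separated from the racemic diastereomer.

Step 2
Reactants: 3 meso-(1R,4S)-1,4-bis[4-(benzyloxy)phenyl]but-2-yne-1,4-diol; 4 4-(benzyloxy)-2-fluorobenzaldehyde (2.1 equiv)
Product: 7 meso-(2S,3R,2''R,3''S)-7,7''-bis(benzyloxy)-2,2''-bis[4-(benzyloxy)phenyl]-3,3''-bichroman-4,4''-dione, via bis(2-formylaryl) ether 5 (not isolated), via alkylidene flavanone aldehyde 6 (not isolated)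
Conditions: NaH (2.1 equiv), DMF, 0 °C; 4, 0 °C to rt; then 3-mesityl-4,5-dimethylthiazol-3-ium perchlorate (20 mol %), K2CO3 (30 mol %), THF, 70 °C, one flask
Reagents that add atoms: none
Why: Proposed new method: the disodium dialkoxide of 3 should displace fluoride from two molecules of 4 (addition–elimination SNAr activated by the ortho formyl group, retention at both carbinol carbons) to give 5; the thiazol-2-ylidene then turns one formyl group into a Breslow intermediate that adds across the alkyne by concerted syn hydroacylation to give the E-enone 6, whose β-carbon C3'' is attacked by the Breslow intermediate of the second formyl group (intramolecular Stetter addition) before the C3 enolate is protonated. The closest known reaction type is the carbene-catalysed alkyne hydroacylation–Stetter cascade of O-propargyl salicylaldehydes; new here are the tethered Stetter partner, the use of both ends of one alkyne, and the aryl ether formation in the same flask by the known alkoxide SNAr on 2-fluorobenzaldehydes. Ring C closes 6-exo-dig onto C3 and ring C'' closes 6-exo-trig onto C3'', the 7-endo modes being disfavoured because the short aryl ether tether brings the formyl carbon to the proximal carbon only. C2 and C2'' are not touched and keep the heterochiral relation of the meso diol, while C3'' (Stetter addition) and C3 (enolate protonation) are both α to a ketone and should equilibrate under the carbonate base to the 2,3-trans diequatorial arrangement in each ring, which for heterochiral C2/C2'' is the meso all-trans isomer. The step needs the second closure to outrun base-induced exo-to-endo migration of the C3=C3'' double bond of 6 and retro-oxa-Michael opening of ring C; the six-membered intramolecular Stetter closure and the use of only catalytic weak base after the NaH has been consumed are meant to secure this.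

Step 3
Reactants: 7 meso-(2S,3R,2''R,3''S)-7,7''-bis(benzyloxy)-2,2''-bis[4-(benzyloxy)phenyl]-3,3''-bichroman-4,4''-dione
Product: 8 meso-(2S,3R,2''R,3''S)-7,7''-dihydroxy-2,2''-bis(4-hydroxyphenyl)-3,3''-bichroman-4,4''-dione (CNP0231820.1)
Conditions: H2 (1 atm), 10% Pd/C, EtOAc–MeOH, rt
Reagents that add atoms: none
Why: Catalytic hydrogenolysis of the four aryl benzyl ethers under neutral conditions involves neither enolisation nor ring opening, so the four stereocentres should be carried through unchanged.

**Compound list**

1 | 4-(benzyloxy)benzaldehyde | O=Cc1ccc(OCc2ccccc2)cc1 | starting material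
2 | acetylene | C#C | starting material
3 | meso-(1R,4S)-1,4-bis[4-(benzyloxy)phenyl]but-2-yne-1,4-diol | O[C@H](c1ccc(OCc2ccccc2)cc1)C#C[C@@H](O)c1ccc(OCc2ccccc2)cc1 | intermediate
4 | 4-(benzyloxy)-2-fluorobenzaldehyde | O=Cc1ccc(OCc2ccccc2)cc1F | starting material
5 | meso-2,2'-{[(1R,4S)-1,4-bis[4-(benzyloxy)phenyl]but-2-yne-1,4-diyl]bis(oxy)}bis[4-(benzyloxy)benzaldehyde] | O=Cc1ccc(OCc2ccccc2)cc1O[C@H](c1ccc(OCc2ccccc2)cc1)C#C[C@@H](Oc1cc(OCc2ccccc2)ccc1C=O)c1ccc(OCc2ccccc2)cc1 | intermediate
6 | rac-(2R,3E)-7-(benzyloxy)-2-[4-(benzyloxy)phenyl]-3-{(2R)-2-[4-(benzyloxy)phenyl]-2-[5-(benzyloxy)-2-formylphenoxy]ethylidene}chroman-4-one (one enantiomer drawn) | O=C1c2ccc(OCc3ccccc3)cc2O[C@H](c2ccc(OCc3ccccc3)cc2)/C1=C\[C@@H](Oc1cc(OCc2ccccc2)ccc1C=O)c1ccc(OCc2ccccc2)cc1 | intermediate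
7 | meso-(2S,3R,2''R,3''S)-7,7''-bis(benzyloxy)-2,2''-bis[4-(benzyloxy)phenyl]-3,3''-bichroman-4,4''-dione | O=C1c2ccc(OCc3ccccc3)cc2O[C@H](c2ccc(OCc3ccccc3)cc2)[C@H]1[C@@H]1C(=O)c2ccc(OCc3ccccc3)cc2O[C@H]1c1ccc(OCc2ccccc2)cc1 | intermediate
8 | meso-(2S,3R,2''R,3''S)-7,7''-dihydroxy-2,2''-bis(4-hydroxyphenyl)-3,3''-bichroman-4,4''-dione (CNP0231820.1) | O=C1c2ccc(O)cc2O[C@H](c2ccc(O)cc2)[C@H]1[C@@H]1C(=O)c2ccc(O)cc2O[C@H]1c1ccc(O)cc1 | target

**Count**

Total step count: 3. Longest linear sequence: 3 steps (1 → 3 → 7 → 8).

**Steps most likely to fail**

Step 2 (proposed new method). The relay may stall in three ways: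
- During the SNAr stage, Oppenauer-type hydride transfer from the secondary sodium alkoxide to the aldehyde may compete.
- After the first ring closure, the exocyclic C3=C3'' double bond of the enone may migrate into ring C before the second closure.
- Enolate-mediated retro-oxa-Michael opening may erode the C2/C2'' relation.

The fallback sets out from 3 and returns at 7 through separately run, known reactions. Diol 3 is etherified under Mitsunobu conditions (PPh3, DIAD, THF, 0 °C) with commercial 4-(benzyloxy)-2-hydroxybenzaldehyde. This forms the C2–O1 and C2''–O1'' bonds with inversion at both centres, which maps the meso diol onto the same meso dialdehyde 5, now isolated without any alkoxide being present. Compound 5 is then submitted to the known carbene-catalysed alkyne hydroacylation (thiazolium salt, catalytic K2CO3, THF, 70 °C) and the reaction is stopped at the alkylidene flavanone aldehyde 6, which is isolated. Ring C'' is closed in a separate intramolecular Stetter reaction with a triazolium precatalyst and Et3N at room temperature, followed by brief equilibration of C3/C3'' with catalytic K2CO3, to reach 7. This fallback makes no compound outside the compound list (F0).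

Step 1. The second carbonyl addition has no facial preference (no 1,4-induction across the alkyne), and the two diastereomers may co-crystallise, so the meso diol may not be obtained pure.

The fallback sets out from 1 and returns at 3 by catalyst-controlled construction of the two carbinol centres with enantiomeric ligands:
- Aldehyde 1 is alkynylated with trimethylsilylacetylene under Me2Zn and (S,S)-ProPhenol to give (R)-1-[4-(benzyloxy)phenyl]-3-(trimethylsilyl)prop-2-yn-1-ol F1.
- Silylation with TBSCl and imidazole gives the bis-silylated compound tert-butyl({(1R)-1-[4-(benzyloxy)phenyl]-3-(trimethylsilyl)prop-2-yn-1-yl}oxy)dimethylsilane F2.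
- K2CO3 in MeOH removes the alkynyl silyl group to give the terminal alkyne tert-butyl({(1S)-1-[4-(benzyloxy)phenyl]prop-2-yn-1-yl}oxy)dimethylsilane F3. The descriptor changes by priority only; the configuration is unchanged.
- A second alkynylation of 1 with F3 under Me2Zn and the enantiomeric (R,R)-ProPhenol sets the new carbinol centre in the opposite sense and gives (1S,4R)-1,4-bis[4-(benzyloxy)phenyl]-4-[(tert-butyldimethylsilyl)oxy]but-2-yn-1-ol F4.
- Tetrabutylammonium fluoride in THF then gives 3.

Which ligand is used first is immaterial for a meso product, as long as the two additions use opposite ligands.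

Step 3. Hydrogenolysis may go too far, either by cleaving the benzylic C2–O1 and C2''–O1'' bonds of the pyranone rings or by reducing the aryl ketones.

The fallback sets out from 7 and returns at 8 by a non-reductive, Lewis-acid dealkylation: BCl3 with pentamethylbenzene as benzyl-cation scavenger in CH2Cl2 at −78 °C, with a methanol quench at low temperature so that C2 and C2'' are not ionised. This fallback makes no compound outside the compound list (F0).

**Further compounds**

F1 | step 1 | (R)-1-[4-(benzyloxy)phenyl]-3-(trimethylsilyl)prop-2-yn-1-ol | O[C@H](c1ccc(OCc2ccccc2)cc1)C#C[Si](C)(C)C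
F2 | step 1 | tert-butyl({(1R)-1-[4-(benzyloxy)phenyl]-3-(trimethylsilyl)prop-2-yn-1-yl}oxy)dimethylsilane | CC(C)(C)[Si](C)(C)O[C@H](c1ccc(OCc2ccccc2)cc1)C#C[Si](C)(C)C
F3 | step 1 | tert-butyl({(1S)-1-[4-(benzyloxy)phenyl]prop-2-yn-1-yl}oxy)dimethylsilane | CC(C)(C)[Si](C)(C)O[C@H](c1ccc(OCc2ccccc2)cc1)C#C
F4 | step 1 | (1S,4R)-1,4-bis[4-(benzyloxy)phenyl]-4-[(tert-butyldimethylsilyl)oxy]but-2-yn-1-ol | CC(C)(C)[Si](C)(C)O[C@H](c1ccc(OCc2ccccc2)cc1)C#C[C@@H](O)c1ccc(OCc2ccccc2)cc1
F0 | step 2 | none | none
F0 | step 3 | none | none
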